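**Plan**

1. Indene locants are used throughout; ring A is the six-membered ring (C3a–C7a) and ring B the five-membered ring (C1, C2, C3, C3a, C7a). C3 is a CH2 allylic to the C3a=C4 alkene of ring A and C2 carries the carboxyl carbon, so C2–C3 can be made by closing a C2 enolate onto a π-allyl spread over C3–C3a–C4.
2. Retrosynthetic cuts, in order: acetate and CO2H oxidation level; C1–CH3; C1–side chain; C2–C3 (ring B); C1–C2 (acetate enolate plus lactone); C7a–CH3; C7–C7a (ring A, from geranic acid).
3. Forward: ring A by acid cyclisation of geranic acid, methylation at C7a, resolution, allylic oxidation to a lactone, β-keto ester 12, carbonate 13. Ring B then closes by palladium allylic alkylation (13 → 14). The Z side chain is joined at C1 by Negishi coupling, the C1 methyl by cuprate addition, then desilylation, acetylation and oxidation.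
4. Stereochemistry: C7a from resolution of acid 5 with (S)-1-phenylethylamine; C1 by substrate control (methyl enters on the face of the C7a methyl, away from C7 and its two methyls); C2 by base equilibration of the aldehyde (formyl trans to the side chain); the Z alkene from a Still–Gennari olefination.

Key step: step 8

Assumption: the less soluble salt of racemic acid 5 with (S)-1-phenylethylamine is taken to contain the (S)-acid; if the pairing is the reverse, (R)-1-phenylethylamine is used and nothing else changes.

**Route**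

Step 1
Reactants: 1 geranic acid
Product: 2 rac-α-cyclogeranic acid (rac-2,6,6-trimethylcyclohex-2-ene-1-carboxylic acid)
Conditions: H3PO4 (85%), toluene, 100 °C
Reagents that add atoms: none
Why: Cation–olefin cyclisation: protonation of the terminal trisubstituted alkene gives a tertiary cation that is captured by the α-carbon of the conjugated alkene in a six-membered closure, and loss of a ring proton should leave the endocyclic (α) alkene; the stereocentre formed is racemic and is erased in step 2.

Step 2
Reactants: 2 rac-α-cyclogeranic acid; 3 iodomethane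
Product: 5 rac-1,2,6,6-tetramethylcyclohex-2-ene-1-carboxylic acid, via dilithium enediolate 4 (not isolated)
Conditions: LiN(i-Pr)2 (2.2 equiv), THF, 0 °C; MeI, −78 → 25 °C; 1 M HCl
Reagents that add atoms: iodomethane 3, CI (the lithium of LiN(i-Pr)2 stays only in 4)
Why: Alkylation of a carboxylic acid dianion: the conjugated enediolate 4 is expected to react with iodomethane at the α-carbon, which creates the quaternary carbon (later C7a) as a racemate.

Step 3
Reactants: 5 rac-1,2,6,6-tetramethylcyclohex-2-ene-1-carboxylic acid; 6 (S)-1-phenylethylamine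
Product: 7 (S)-1-phenylethylammonium (1S)-1,2,6,6-tetramethylcyclohex-2-ene-1-carboxylate
Conditions: (S)-PhCH(Me)NH2 (0.6 equiv), acetone, reflux → 5 °C; recrystallisation from acetone
Reagents that add atoms: (S)-1-phenylethylamine 6, C[C@H](N)c1ccccc1
Why: Classical resolution through diastereomeric salts: the two salts differ in solubility and the quaternary centre cannot epimerise, so crystallisation should deliver the salt of the (S)-acid and thereby fix C7a for the whole route.

Step 4
Reactants: 7 (S)-1-phenylethylammonium (1S)-1,2,6,6-tetramethylcyclohex-2-ene-1-carboxylate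
Product: 8 (1S)-1,2,6,6-tetramethylcyclohex-2-ene-1-carboxylic acid
Conditions: 1 M HCl, Et2O, 0 °C
Reagents that add atoms: none
Why: Proton transfer from the mineral acid frees the carboxylic acid into the organic phase and leaves the amine hydrochloride in water, without touching the stereocentre.

Step 5
Reactants: 8 (1S)-1,2,6,6-tetramethylcyclohex-2-ene-1-carboxylic acid
Product: 10 (7aS)-7,7,7a-trimethyl-5,6,7,7a-tetrahydro-2-benzofuran-1(3H)-one, via hydroxy acid 9 (not isolated)
Conditions: SeO2 (0.5 equiv), t-BuOOH, CH2Cl2, 25 °C; then TsOH (cat.), CH2Cl2, 25 °C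
Reagents that add atoms: tert-butyl hydroperoxide, CC(C)(C)OO (terminal oxidant; the oxygen is passed on through SeO2, O=[Se]=O)
Why: SeO2 allylic oxidation (ene reaction followed by [2,3]-sigmatropic shift) should occur at the ring methyl, the only C–H-bearing position on the more substituted alkene carbon because the ring α-position is quaternary, and the γ-hydroxy acid 9 then closes to the five-membered lactone under acid catalysis.

Step 6
Reactants: 10 (7aS)-7,7,7a-trimethyl-5,6,7,7a-tetrahydro-2-benzofuran-1(3H)-one; 11 methyl acetate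
Product: 12 methyl 3-[(1S)-2-(hydroxymethyl)-1,6,6-trimethylcyclohex-2-en-1-yl]-3-oxopropanoate
Conditions: LiN(i-Pr)2 (2.5 equiv), MeOAc (2.5 equiv), THF, −78 °C; add 10, −78 → −20 °C; AcOH, −78 °C
Reagents that add atoms: methyl acetate 11, COC(C)=O
Why: Crossed Claisen acylation: the lithium enolate of methyl acetate adds to the non-enolisable lactone carbonyl and the ring opens to the β-keto ester enolate and the alkoxide, a second equivalent of enolate serving as base; 12 is expected to equilibrate with its cyclic hemiketal.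

Step 7
Reactants: 12 methyl 3-[(1S)-2-(hydroxymethyl)-1,6,6-trimethylcyclohex-2-en-1-yl]-3-oxopropanoate
Product: 13 methyl 3-[(1S)-2-{[(methoxycarbonyl)oxy]methyl}-1,6,6-trimethylcyclohex-2-en-1-yl]-3-oxopropanoate
Conditions: ClCO2Me (1.5 equiv), pyridine, CH2Cl2, 0 °C
Reagents that add atoms: methyl chloroformate, COC(=O)Cl
Why: O-acylation of the primary allylic alcohol by a chloroformate under pyridine catalysis; any hemiketal form drains through the open hydroxy ketone, and the β-keto ester is not acylated under these weakly basic conditions.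

Step 8
Reactants: 13 methyl 3-[(1S)-2-{[(methoxycarbonyl)oxy]methyl}-1,6,6-trimethylcyclohex-2-en-1-yl]-3-oxopropanoate
Product: 14 methyl (7aS)-7,7,7a-trimethyl-1-oxo-2,3,5,6,7,7a-hexahydro-1H-indene-2-carboxylate (C2 epimers and enol, interconverting)
Conditions: Pd(PPh3)4 (5 mol%), THF, 65 °C
Reagents that add atoms: none
Why: Zerovalent palladium ionises the allylic carbonate with loss of CO2 to a π-allyl complex of divalent palladium over C3–C3a–C4, and the methoxide set free deprotonates the β-keto ester, whose C2 carbon attacks the primary terminus C3 on the face away from the metal, forming C2–C3 and returning the alkene to C3a=C4. The closest known reaction is the intramolecular Tsuji–Trost alkylation of β-keto esters, and closure of an enolate onto the terminus of a π-allyl that carries the tether on its central carbon is the ring-forming event of palladium trimethylenemethane cyclopentane annulations. Ring B closes as a five-membered ring with palladium leaving from outside the ring (exo with respect to the bond being broken, with the C1 carbonyl inside the ring), a mode that base-mediated alkylation of β-keto esters avoids in favour of O-alkylation but that palladium catalysis is known to deliver. No lasting stereocentre is formed: C2 arises as an enolisable centre and C7a is not touched. The step needs C- over O-alkylation and C3 over C4 attack; the first is secured because the O-alkylated product is itself an allylic enol ether that re-ionises and funnels to the ketone, the second because C3 is the unsubstituted exocyclic terminus and leads to the fused bicycle with the trisubstituted ring alkene, whereas C4 is a secondary ring carbon whose alkylation would give a bridged bicyclo[3.2.1]octane.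

Step 9
Reactants: 14 methyl (7aS)-7,7,7a-trimethyl-1-oxo-2,3,5,6,7,7a-hexahydro-1H-indene-2-carboxylate
Product: 15 methyl (7aS)-7,7,7a-trimethyl-1-{[(trifluoromethyl)sulfonyl]oxy}-3,5,6,7-tetrahydro-7aH-indene-2-carboxylate (enol triflate, C1=C2)
Conditions: Tf2O (1.2 equiv), i-Pr2NEt (1.5 equiv), CH2Cl2, −78 → 0 °C
Reagents that add atoms: trifluoromethanesulfonic anhydride, O=S(=O)(OS(=O)(=O)C(F)(F)F)C(F)(F)F
Why: Enol triflate formation from a β-keto ester: only C2 can enolise because C7a is quaternary, so O-sulfonylation of the amine-generated enolate should give the C1=C2 triflate conjugated with the ester.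

Step 10
Reactants: 16 3-[(tert-butyldimethylsilyl)oxy]propanal; 17 ethyl 2-[bis(2,2,2-trifluoroethoxy)phosphoryl]propanoate
Product: 18 ethyl (2Z)-5-[(tert-butyldimethylsilyl)oxy]-2-methylpent-2-enoate
Conditions: KN(SiMe3)2, 18-crown-6, THF, −78 °C
Reagents that add atoms: phosphonate 17, CCOC(=O)C(C)P(=O)(OCC(F)(F)F)OCC(F)(F)F
Why: Still–Gennari variant of the Horner–Wadsworth–Emmons olefination: the electron-poor bis(trifluoroethyl) phosphonate under dissociating conditions eliminates quickly from the kinetic adduct and should give the Z trisubstituted enoate, with the ester cis to the chain.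

Step 11
Reactants: 18 ethyl (2Z)-5-[(tert-butyldimethylsilyl)oxy]-2-methylpent-2-enoate
Product: 19 (2Z)-5-[(tert-butyldimethylsilyl)oxy]-2-methylpent-2-en-1-ol
Conditions: i-Bu2AlH (2.5 equiv), CH2Cl2, −78 °C
Reagents that add atoms: none
Why: Hydride reduction of the conjugated ester to the allylic alcohol at low temperature, which leaves the alkene geometry and the silyl ether untouched.

Step 12
Reactants: 19 (2Z)-5-[(tert-butyldimethylsilyl)oxy]-2-methylpent-2-en-1-ol
Product: 20 tert-butyl{[(2Z)-5-{[tert-butyl(dimethyl)silyl]oxy}-2-methylpent-2-en-1-yl]oxy}diphenylsilane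
Conditions: t-BuPh2SiCl, imidazole, DMF, 25 °C
Reagents that add atoms: tert-butyl(chloro)diphenylsilane, CC(C)(C)[Si](Cl)(c1ccccc1)c1ccccc1
Why: Imidazole-promoted silylation of a primary alcohol; the bulkier diphenylsilyl group is chosen so that it outlasts the dimethylsilyl ether in the next step and survives all later ones.

Step 13
Reactants: 20 tert-butyl{[(2Z)-5-{[tert-butyl(dimethyl)silyl]oxy}-2-methylpent-2-en-1-yl]oxy}diphenylsilane
Product: 21 (3Z)-5-[(tert-butyldiphenylsilyl)oxy]-4-methylpent-3-en-1-ol
Conditions: PPTS (cat.), EtOH, 45 °C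
Reagents that add atoms: none
Why: Mild acid-catalysed alcoholysis removes the less hindered tert-butyldimethylsilyl ether, whereas the tert-butyldiphenylsilyl ether is far more stable to acid.

Step 14
Reactants: 21 (3Z)-5-[(tert-butyldiphenylsilyl)oxy]-4-methylpent-3-en-1-ol
Product: 22 tert-butyl{[(2Z)-5-iodo-2-methylpent-2-en-1-yl]oxy}diphenylsilane
Conditions: I2, PPh3, imidazole, CH2Cl2, 0 → 25 °C
Reagents that add atoms: iodine, II
Why: Appel-type iodination (Garegg–Samuelsson conditions) converts the primary alcohol to the iodide by SN2 displacement of the oxyphosphonium ion without affecting the remote alkene geometry.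

Step 15
Reactants: 15 enol triflate; 22 tert-butyl{[(2Z)-5-iodo-2-methylpent-2-en-1-yl]oxy}diphenylsilane
Product: 24 methyl (7aS)-1-[(3Z)-5-(tert-butyldiphenylsilyloxy)-4-methylpent-3-en-1-yl]-7,7,7a-trimethyl-3,5,6,7-tetrahydro-7aH-indene-2-carboxylate, via alkylzinc iodide 23 (not isolated)
Conditions: 22, Zn, LiCl, THF, 40 °C; then 15, PdCl2(dppf) (5 mol%), THF/NMP, 60 °C
Reagents that add atoms: iodide 22 as its zinc reagent 23, CC(C)(C)[Si](OC/C(C)=C\CCI)(c1ccccc1)c1ccccc1 (zinc, [Zn], stays only in 23)
Why: Negishi coupling: LiCl-assisted zinc insertion into the primary iodide gives alkylzinc iodide 23, which should transmetalate to the palladium complex formed by oxidative addition of the electron-poor enol triflate; the wide-bite-angle dppf ligand favours reductive elimination over β-hydride loss, and the Z alkene is a spectator.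

Step 16
Reactants: 24 coupled enoate
Product: 25 [(7aS)-1-[(3Z)-5-(tert-butyldiphenylsilyloxy)-4-methylpent-3-en-1-yl]-7,7,7a-trimethyl-3,5,6,7-tetrahydro-7aH-inden-2-yl]methanol
Conditions: i-Bu2AlH (3 equiv), CH2Cl2, −78 → 0 °C
Reagents that add atoms: none
Why: 1,2-Hydride reduction of the tetrasubstituted conjugated ester to the allylic alcohol; the silyl ether and the alkenes are inert.

Step 17
Reactants: 25 allylic alcohol
Product: 26 (7aS)-1-[(3Z)-5-(tert-butyldiphenylsilyloxy)-4-methylpent-3-en-1-yl]-7,7,7a-trimethyl-3,5,6,7-tetrahydro-7aH-indene-2-carbaldehyde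
Conditions: Dess–Martin periodinane, CH2Cl2, 25 °C
Reagents that add atoms: none
Why: Dess–Martin oxidation of the primary allylic alcohol to the enal under near-neutral conditions that neither isomerise the alkenes nor cleave the silyl ether.

Step 18
Reactants: 26 enal; 27 methyllithium
Product: 29 (1R,2S,7aS)-1-[(3Z)-5-(tert-butyldiphenylsilyloxy)-4-methylpent-3-en-1-yl]-1,7,7,7a-tetramethyl-2,3,5,6,7,7a-hexahydro-1H-indene-2-carbaldehyde, via trimethylsilyl enol ether 28 (not isolated)
Conditions: Me2CuLi (from MeLi and CuI, 3 equiv), Me3SiCl, Et2O/THF, −78 → −30 °C; then K2CO3, MeOH, 25 °C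
Reagents that add atoms: methyllithium 27, [Li]C, used as lithium dimethylcuprate, [Li+].C[Cu-]C (chlorotrimethylsilane, C[Si](C)(C)Cl, stays only in 28)
Why: Chlorosilane-accelerated conjugate addition of a Gilman cuprate to the β,β-disubstituted enal: the methyl group should enter C1 on the face of ring B that bears the C7a methyl, because the other face is blocked by C7 with its geminal methyls, which sets C1 (R) with the two methyls cis; methanolysis of silyl enol ether 28 and carbonate-mediated equilibration are then expected to set C2 (S) thermodynamically, the formyl group settling trans to the side chain, which would otherwise be squeezed between it and C7.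

Step 19
Reactants: 29 silyl-protected aldehyde
Product: 30 (1R,2S,7aS)-1-[(3Z)-5-hydroxy-4-methylpent-3-en-1-yl]-1,7,7,7a-tetramethyl-2,3,5,6,7,7a-hexahydro-1H-indene-2-carbaldehyde
Conditions: Bu4NF, AcOH, THF, 25 °C
Reagents that add atoms: none
Why: Fluoride-induced cleavage of the silyl ether, driven by the strong Si–F bond and buffered with acetic acid so that the aldehyde is not exposed to basic fluoride.

Step 20
Reactants: 30 hydroxy aldehyde; 31 acetic anhydride
Product: 32 (2Z)-5-[(1R,2S,7aS)-2-formyl-1,7,7,7a-tetramethyl-2,3,5,6,7,7a-hexahydro-1H-inden-1-yl]-2-methylpent-2-en-1-yl acetate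
Conditions: Ac2O, pyridine, DMAP (cat.), CH2Cl2, 0 → 25 °C
Reagents that add atoms: acetic anhydride 31, CC(=O)OC(C)=O
Why: Nucleophile-catalysed acetylation of the primary allylic alcohol; the hindered aldehyde does not react.

Step 21
Reactants: 32 acetoxy aldehyde
Product: 33 (1R,2S,7aS)-1-[(3Z)-5-(acetyloxy)-4-methylpent-3-en-1-yl]-1,7,7,7a-tetramethyl-2,3,5,6,7,7a-hexahydro-1H-indene-2-carboxylic acid (target)
Conditions: NaClO2, NaH2PO4, 2-methyl-2-butene, t-BuOH/H2O, 25 °C
Reagents that add atoms: sodium chlorite, [Na+].[O-]Cl=O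
Why: Pinnick (Lindgren–Kraus) oxidation converts the aldehyde to the acid with chlorous acid under buffered conditions that should not epimerise C2, while 2-methyl-2-butene traps hypochlorous acid and so protects both trisubstituted alkenes, and the acetate survives.

**Compound list**

1 | geranic acid | CC(C)=CCC/C(C)=C/C(=O)O | starting material
2 | rac-α-cyclogeranic acid | CC1=CCCC(C)(C)C1C(=O)O | intermediate
3 | iodomethane | CI | starting material
4 | dilithium enediolate of 2 | [Li+].[Li+].CC1=CCCC(C)(C)C1=C([O-])[O-] | intermediate (not isolated)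
5 | rac-1,2,6,6-tetramethylcyclohex-2-ene-1-carboxylic acid | CC1=CCCC(C)(C)C1(C)C(=O)O | intermediate
6 | (S)-1-phenylethylamine | C[C@H](N)c1ccccc1 | starting material
7 | (S)-1-phenylethylammonium (1S)-1,2,6,6-tetramethylcyclohex-2-ene-1-carboxylate | C[C@H]([NH3+])c1ccccc1.CC1=CCCC(C)(C)[C@]1(C)C(=O)[O-] | intermediate
8 | (1S)-1,2,6,6-tetramethylcyclohex-2-ene-1-carboxylic acid | CC1=CCCC(C)(C)[C@]1(C)C(=O)O | intermediate
9 | (1S)-2-(hydroxymethyl)-1,6,6-trimethylcyclohex-2-ene-1-carboxylic acid | OCC1=CCCC(C)(C)[C@]1(C)C(=O)O | intermediate (not isolated)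
10 | (7aS)-7,7,7a-trimethyl-5,6,7,7a-tetrahydro-2-benzofuran-1(3H)-one | O=C1OCC2=CCCC(C)(C)[C@@]21C | intermediate
11 | methyl acetate | COC(C)=O | starting material
12 | methyl 3-[(1S)-2-(hydroxymethyl)-1,6,6-trimethylcyclohex-2-en-1-yl]-3-oxopropanoate | COC(=O)CC(=O)[C@@]1(C)C(C)(C)CCC=C1CO | intermediate
13 | methyl 3-[(1S)-2-{[(methoxycarbonyl)oxy]methyl}-1,6,6-trimethylcyclohex-2-en-1-yl]-3-oxopropanoate | COC(=O)CC(=O)[C@@]1(C)C(C)(C)CCC=C1COC(=O)OC | intermediate
14 | methyl (7aS)-7,7,7a-trimethyl-1-oxo-2,3,5,6,7,7a-hexahydro-1H-indene-2-carboxylate (C2 epimerisable) | O=C1C(C(=O)OC)CC2=CCCC(C)(C)[C@@]21C | intermediate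
15 | methyl (7aS)-7,7,7a-trimethyl-1-{[(trifluoromethyl)sulfonyl]oxy}-3,5,6,7-tetrahydro-7aH-indene-2-carboxylate | O=S(=O)(OC1=C(C(=O)OC)CC2=CCCC(C)(C)[C@@]21C)C(F)(F)F | intermediate
16 | 3-[(tert-butyldimethylsilyl)oxy]propanal | CC(C)(C)[Si](C)(C)OCCC=O | starting material
17 | ethyl 2-[bis(2,2,2-trifluoroethoxy)phosphoryl]propanoate | CCOC(=O)C(C)P(=O)(OCC(F)(F)F)OCC(F)(F)F | starting material
18 | ethyl (2Z)-5-[(tert-butyldimethylsilyl)oxy]-2-methylpent-2-enoate | CCOC(=O)/C(C)=C\CCO[Si](C)(C)C(C)(C)C | intermediate
19 | (2Z)-5-[(tert-butyldimethylsilyl)oxy]-2-methylpent-2-en-1-ol | OC/C(C)=C\CCO[Si](C)(C)C(C)(C)C | intermediate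
20 | tert-butyl{[(2Z)-5-{[tert-butyl(dimethyl)silyl]oxy}-2-methylpent-2-en-1-yl]oxy}diphenylsilane | CC(C)(C)[Si](OC/C(C)=C\CCO[Si](C)(C)C(C)(C)C)(c1ccccc1)c1ccccc1 | intermediate
21 | (3Z)-5-[(tert-butyldiphenylsilyl)oxy]-4-methylpent-3-en-1-ol | CC(C)(C)[Si](OC/C(C)=C\CCO)(c1ccccc1)c1ccccc1 | intermediate
22 | tert-butyl{[(2Z)-5-iodo-2-methylpent-2-en-1-yl]oxy}diphenylsilane | CC(C)(C)[Si](OC/C(C)=C\CCI)(c1ccccc1)c1ccccc1 | intermediate
23 | [(3Z)-5-(tert-butyldiphenylsilyloxy)-4-methylpent-3-en-1-yl]zinc iodide | CC(C)(C)[Si](OC/C(C)=C\CC[Zn]I)(c1ccccc1)c1ccccc1 | intermediate (not isolated)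
24 | methyl (7aS)-1-[(3Z)-5-(tert-butyldiphenylsilyloxy)-4-methylpent-3-en-1-yl]-7,7,7a-trimethyl-3,5,6,7-tetrahydro-7aH-indene-2-carboxylate | CC(C)(C)[Si](OC/C(C)=C\CCC1=C(C(=O)OC)CC2=CCCC(C)(C)[C@@]21C)(c3ccccc3)c4ccccc4 | intermediate
25 | [(7aS)-1-[(3Z)-5-(tert-butyldiphenylsilyloxy)-4-methylpent-3-en-1-yl]-7,7,7a-trimethyl-3,5,6,7-tetrahydro-7aH-inden-2-yl]methanol | CC(C)(C)[Si](OC/C(C)=C\CCC1=C(CO)CC2=CCCC(C)(C)[C@@]21C)(c3ccccc3)c4ccccc4 | intermediate
26 | (7aS)-1-[(3Z)-5-(tert-butyldiphenylsilyloxy)-4-methylpent-3-en-1-yl]-7,7,7a-trimethyl-3,5,6,7-tetrahydro-7aH-indene-2-carbaldehyde | CC(C)(C)[Si](OC/C(C)=C\CCC1=C(C=O)CC2=CCCC(C)(C)[C@@]21C)(c3ccccc3)c4ccccc4 | intermediate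
27 | methyllithium | [Li]C | starting material
28 | trimethylsilyl enol ether of 29 (C2=CH–OSiMe3, C1 quaternary) | CC(C)(C)[Si](OC/C(C)=C\CC[C@]1(C)C(=CO[Si](C)(C)C)CC2=CCCC(C)(C)[C@@]21C)(c3ccccc3)c4ccccc4 | intermediate (not isolated)
29 | (1R,2S,7aS)-1-[(3Z)-5-(tert-butyldiphenylsilyloxy)-4-methylpent-3-en-1-yl]-1,7,7,7a-tetramethyl-2,3,5,6,7,7a-hexahydro-1H-indene-2-carbaldehyde | CC(C)(C)[Si](OC/C(C)=C\CC[C@]1(C)[C@@H](C=O)CC2=CCCC(C)(C)[C@@]21C)(c3ccccc3)c4ccccc4 | intermediate
30 | (1R,2S,7aS)-1-[(3Z)-5-hydroxy-4-methylpent-3-en-1-yl]-1,7,7,7a-tetramethyl-2,3,5,6,7,7a-hexahydro-1H-indene-2-carbaldehyde | OC/C(C)=C\CC[C@]1(C)[C@@H](C=O)CC2=CCCC(C)(C)[C@@]21C | intermediate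
31 | acetic anhydride | CC(=O)OC(C)=O | starting material
32 | (2Z)-5-[(1R,2S,7aS)-2-formyl-1,7,7,7a-tetramethyl-2,3,5,6,7,7a-hexahydro-1H-inden-1-yl]-2-methylpent-2-en-1-yl acetate | CC(=O)OC/C(C)=C\CC[C@]1(C)[C@@H](C=O)CC2=CCCC(C)(C)[C@@]21C | intermediate
33 | (1R,2S,7aS)-1-[(3Z)-5-(acetyloxy)-4-methylpent-3-en-1-yl]-1,7,7,7a-tetramethyl-2,3,5,6,7,7a-hexahydro-1H-indene-2-carboxylic acid | CC(=O)OC/C(C)=C\CC[C@]1(C)[C@@H](C(=O)O)CC2=CCCC(C)(C)[C@@]21C | target

**Step count and risks**

Total: 21 steps. Longest linear sequence: 16 steps (steps 1–9 and 15–21); the side chain takes 5 steps (10–14).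

The three steps most likely to fail:

Step 18. The conjugate addition may stall at a fully substituted β-carbon next to the quaternary C7a, so that 1,2-addition or reduction of the enal takes over, and the facial preference may be incomplete. The fallback sets out from allylic alcohol 25. Hydroxyl-accelerated Simmons–Smith cyclopropanation (Et2Zn, CH2I2, CH2Cl2, 0 °C) of the C1=C2 alkene on the same, less hindered face should give the cyclopropylcarbinol F5. Dess–Martin oxidation gives the cyclopropyl aldehyde F6. Dissolving-metal reduction (Li, NH3/THF, −78 °C, limited equivalents so that the arylsilane is spared) should cleave the cyclopropane bond between C2 and the bridging CH2, which places the carbanion on the primary carbon and turns that CH2 into the C1 methyl. Equilibration with K2CO3 in MeOH then returns to the route at aldehyde 29.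

Step 8. The cyclisation may stop at O-alkylation if the enol ether does not re-ionise, closure through the ring terminus C4 may compete, or the allyl complex may lose a β-hydrogen to give a diene. The fallback sets out from lactone 10 and closes ring B at C1–C2 instead. Opening of the allylic lactone with NaCH(CO2Me)2 under Pd(PPh3)4 catalysis (THF, 65 °C) should give the malonate acid F1. Methylation (MeI, K2CO3, DMF) gives the triester F2. Krapcho demethoxycarbonylation (LiCl, wet DMSO, 150 °C) gives the diester F3. Dieckmann condensation (KOt-Bu, THF) can only form the enolate on the C2 side, since C7a bears no hydrogen, and returns to the route at β-keto ester 14.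

Step 15. Transmetalation and reductive elimination at the hindered C1 may be slow, so that β-hydride loss from the alkylpalladium species and reduction of the triflate win. The fallback sets out from β-keto ester 14. Phosphorylation (NaH, ClP(O)(OEt)2, Et2O, 0 °C) gives the enol diethyl phosphate F4. Addition–elimination with the lithium dialkylcuprate made from iodide 22 (t-BuLi, Et2O, −78 °C; then CuI) replaces the phosphate by the side chain and returns to the route at enoate 24.

**Further compounds**

F1 | step 8 | (1S)-2-[3-methoxy-2-(methoxycarbonyl)-3-oxopropyl]-1,6,6-trimethylcyclohex-2-ene-1-carboxylic acid | COC(=O)C(CC1=CCCC(C)(C)[C@]1(C)C(=O)O)C(=O)OC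
F2 | step 8 | dimethyl 2-{[(6S)-6-(methoxycarbonyl)-5,5,6-trimethylcyclohex-1-en-1-yl]methyl}propanedioate | COC(=O)C(CC1=CCCC(C)(C)[C@]1(C)C(=O)OC)C(=O)OC
F3 | step 8 | methyl (1S)-2-(3-methoxy-3-oxopropyl)-1,6,6-trimethylcyclohex-2-ene-1-carboxylate | COC(=O)CCC1=CCCC(C)(C)[C@]1(C)C(=O)OC
F4 | step 15 | methyl (7aS)-1-[(diethoxyphosphoryl)oxy]-7,7,7a-trimethyl-3,5,6,7-tetrahydro-7aH-indene-2-carboxylate | CCOP(=O)(OCC)OC1=C(C(=O)OC)CC2=CCCC(C)(C)[C@@]21C
F5 | step 18 | cyclopropylcarbinol (25 with a CH2 bridging C1 and C2 on the face of the C7a methyl, CH2OH on C2) | CC(C)(C)[Si](OC/C(C)=C\CC[C@]12C[C@@]1(CO)CC3=CCCC(C)(C)[C@@]32C)(c5ccccc5)c6ccccc6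
F6 | step 18 | cyclopropyl aldehyde (F5 with CHO in place of CH2OH) | CC(C)(C)[Si](OC/C(C)=C\CC[C@]12C[C@@]1(C=O)CC3=CCCC(C)(C)[C@@]32C)(c5ccccc5)c6ccccc6
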